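**Plan**

1. Carotenoid numbering is used (acetylenic end: ring C1–C6, C7≡C8; dihydro end: ring C1'–C6', C7'H2–C8'H2). The C40 chain is cut at C11=C12 and C11'=C12' (two Wittig reactions) into the C10 dialdehyde and two C15 phosphonium salts; the acetylenic C15 unit is cut at C6–C7 (Sonogashira) into an actinol-derived enol triflate and (E)-3-methylpent-2-en-4-yn-1-ol.
2. The dihydro end ring is opened at C4'–C3' and C1'–C2' together. Its only double bond, the tetrasubstituted C5'=C6', lies between C4'H2 and the quaternary C1'Me2 and faces the two-carbon edge C2'H2–C3'H(OH); this is the pattern left by a [4+2] cycloaddition of a 2,4-dimethylpenta-1,3-dien-3-yl diene (C4'=C5'–C6'=C1') with a vinylborane used as a vinyl alcohol equivalent.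
3. The acyclic diene is cut at C6'–C7' (B-alkyl Suzuki) into a dienyl triflate (from isobutyric Weinreb amide and isopropenyl Grignard) and the hydroborated silyl ether of (E)-3-methylpenta-2,4-dien-1-ol.
4. Forward order: acyclic triene, then the dihydro end ring by cycloaddition/oxidation, then its C15 salt; separately the acetylenic C15 salt; C15 + C10 gives the C25 aldehyde; C25 + C15' gives C40; desilylation.
5. Stereochemistry: C3 from (4R,6R)-actinol; C3' from the Ipc2B group on the dienophile (reagent control, C–B oxidation with retention); 9E and 9'E from the purchased (E)-enynol, 13E/13'E from the C10 dialdehyde, 11E/11'E by Wittig reaction followed by thermal Z→E relaxation.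

Key step: step 6

Assumption (step 6): the sense of induction by the Ipc2B group has no precedent to lean on; the route is written for whichever enantiomer of DIP-Cl is found to give (3'R).

**Route**

Step 1
Reactants: 1 N-methoxy-N-methylisobutyramide; 2 isopropenylmagnesium bromide
Product: 4 2,4-dimethylpent-1-en-3-one, via bromomagnesium hemiaminal 3 (not isolated)
Conditions: THF, 0 °C → rt; cold 1 M HCl
Reagents that add atoms: none
Why: Weinreb ketone synthesis, in which the chelated tetrahedral adduct 3 holds the acyl carbon until work-up so that the enone is not attacked a second time.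

Step 2
Reactants: 4 2,4-dimethylpent-1-en-3-one
Product: 6 2,4-dimethylpenta-1,3-dien-3-yl trifluoromethanesulfonate, via potassium dienolate 5 (not isolated)
Conditions: KHMDS, THF, −78 °C; PhNTf2, −78 → 0 °C
Reagents that add atoms: N-phenylbis(trifluoromethanesulfonimide), O=S(=O)(N(c1ccccc1)S(=O)(=O)C(F)(F)F)C(F)(F)F
Why: The isopropyl methine is the only acidic α-CH of 4, so enolisation can give only the cross-conjugated dienolate 5, and O-sulfonylation (enol triflate formation) fixes the tetrasubstituted C=C.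

Step 3
Reactants: 7 (E)-3-methylpent-2-en-4-yn-1-ol
Product: 8 tert-butyldimethyl{[(2E)-3-methylpent-2-en-4-yn-1-yl]oxy}silane
Conditions: TBSCl, imidazole, CH2Cl2, 0 °C → rt
Reagents that add atoms: tert-butyldimethylsilyl chloride, CC(C)(C)[Si](C)(C)Cl
Why: Imidazole-mediated silylation of the primary alcohol keeps the OH away from the borane reagents of steps 5 and 6.

Step 4
Reactants: 8 silyl enynyl ether
Product: 9 tert-butyldimethyl{[(2E)-3-methylpenta-2,4-dien-1-yl]oxy}silane
Conditions: H2 (1 atm), Lindlar catalyst, quinoline, hexane, rt, stopped after 1 equiv H2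
Reagents that add atoms: none
Why: Lindlar semi-hydrogenation should stop at the vinyl group and leave the trisubstituted (E)-olefin, whose geometry is that of purchased 7, untouched.

Step 5
Reactants: 9 silyl dienyl ether; 10 9-borabicyclo[3.3.1]nonane; 6 dienyl triflate
Product: 12 tert-butyl{[(2E)-3,7-dimethyl-6-(propan-2-ylidene)octa-2,7-dien-1-yl]oxy}dimethylsilane, via alkylborane 11 (not isolated)
Conditions: 9-BBN, THF, 0 °C → rt; then 6, PdCl2(dppf) (5 mol %), AsPh3, aq. K3PO4, DMF, rt → 50 °C
Reagents that add atoms: none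
Why: 9-BBN should add anti-Markovnikov to the monosubstituted vinyl group only, and B-alkyl Suzuki–Miyaura coupling of the primary borane with the activated dienyl triflate forms C6'–C7'.

Step 6
Reactants: 12 triene; 13 vinylmagnesium bromide; 14 B-chlorodiisopinocampheylborane of the enantiomeric series that gives 17
Product: 17 (1R)-4-[(3E)-5-(tert-butyldimethylsilyloxy)-3-methylpent-3-en-1-yl]-3,5,5-trimethylcyclohex-3-en-1-ol, via B-vinyldiisopinocampheylborane 15 (not isolated), via cycloadduct borane 16 (not isolated)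
Conditions: 14 + 13, Et2O, −78 → 0 °C, salts filtered off; solvent exchanged for toluene, 12, 25–40 °C; then 3 M NaOH, 30% H2O2, THF, 0 °C → rt
Reagents that add atoms: hydrogen peroxide, OO
Why: Proposed new method: the closest known reaction type is the Diels–Alder reaction of B-vinyl dialkylboranes (B-vinyl-9-BBN type) with acyclic dienes followed by retentive C–B oxidation, used as a vinyl alcohol equivalent; new here are the chiral diisopinocampheylboryl controller and the 1,1,2,3-tetrasubstituted diene. Mechanistically the empty boron p orbital lowers the vinyl LUMO and the trialkylated diene 12 (high HOMO, s-trans form destabilised by the clash of the C5' methyl with the inner C1' methyl) adds in one concerted, asynchronous, suprafacial [4+2] step, so that C4'–C3' and C1'–C2' form together and the six-membered ring is closed by intermolecular cycloaddition with the new π bond left at C5'=C6'. The step needs regioselectivity (boron-bearing carbon to the C4'H2 terminus, unsubstituted dienophile carbon to C1'Me2), and the gem-dimethyl terminus of the diene secures it by repelling the bulky dialkylboryl group, the same steric control that gives "meta" adducts from bulky vinylboranes and 1-substituted dienes, while the para-directing effects of the C5' methyl and the C6' chain oppose each other. The single new stereocentre C3' is controlled by the reagent: the C2-symmetric Ipc2B unit shields one π face of the coplanar B–CH=CH2 group with its 2-methyl groups, and alkaline H2O2 then replaces boron by OH with retention. The isolated trisubstituted olefin and the silyl ether do not react with vinylboranes, and the quaternary C1' is formed from the unsubstituted CH2 of the dienophile, the least hindered way to make it.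

Step 7
Reactants: 17 silyl ether alcohol
Product: 18 (1R)-4-[(3E)-5-hydroxy-3-methylpent-3-en-1-yl]-3,5,5-trimethylcyclohex-3-en-1-ol
Conditions: TBAF, THF, 0 °C → rt
Reagents that add atoms: none
Why: Fluoride desilylation frees the primary allylic alcohol without touching either olefin or the C3' stereocentre.

Step 8
Reactants: 18 diol
Product: 20 {(2E)-5-[(4R)-4-hydroxy-2,6,6-trimethylcyclohex-1-en-1-yl]-3-methylpent-2-en-1-yl}triphenylphosphonium bromide, via allylic bromide 19 (not isolated)
Conditions: NBS, Me2S, CH2Cl2, −20 → 0 °C; then PPh3, CH2Cl2/EtOAc, rt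
Reagents that add atoms: N-bromosuccinimide, O=C1CCC(=O)N1Br; triphenylphosphine, c1ccc(cc1)P(c1ccccc1)c1ccccc1
Why: Corey–Kim bromination converts only the allylic OH (the saturated 3'-OH returns on work-up) with retention of the 9'E geometry, and SN2 quaternisation by PPh3 gives the Wittig salt.

Step 9
Reactants: 21 (4R,6R)-4-hydroxy-2,2,6-trimethylcyclohexanone (actinol)
Product: 22 (4R,6R)-4-(tert-butyldimethylsilyloxy)-2,2,6-trimethylcyclohexanone
Conditions: TBSCl, imidazole, DMF, rt
Reagents that add atoms: tert-butyldimethylsilyl chloride, CC(C)(C)[Si](C)(C)Cl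
Why: Silylation protects the carbinol (the future C3 stereocentre) for the enolate chemistry of step 10.

Step 10
Reactants: 22 silylated actinol
Product: 24 (4R)-4-(tert-butyldimethylsilyloxy)-2,6,6-trimethylcyclohex-1-en-1-yl trifluoromethanesulfonate, via lithium enolate 23 (not isolated)
Conditions: LDA, THF, −78 °C; PhNTf2, −78 °C → rt
Reagents that add atoms: N-phenylbis(trifluoromethanesulfonimide), O=S(=O)(N(c1ccccc1)S(=O)(=O)C(F)(F)F)C(F)(F)F
Why: The ketone has a single α-CH (the other α-carbon is quaternary), so enol triflate formation can give only the tetrasubstituted triflate; the methyl-bearing stereocentre becomes sp2 and the carbinol centre is untouched.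

Step 11
Reactants: 24 enol triflate; 7 (E)-3-methylpent-2-en-4-yn-1-ol
Product: 25 (2E)-5-[(4R)-4-(tert-butyldimethylsilyloxy)-2,6,6-trimethylcyclohex-1-en-1-yl]-3-methylpent-2-en-4-yn-1-ol
Conditions: Pd(PPh3)4 (5 mol %), CuI (10 mol %), i-Pr2NH, DMF, rt
Reagents that add atoms: none
Why: Sonogashira coupling of the enol triflate with the terminal alkyne forms C6–C7 and carries the 9E geometry of 7 into the C15 unit.

Step 12
Reactants: 25 C15 enynol
Product: 27 {(2E)-5-[(4R)-4-(tert-butyldimethylsilyloxy)-2,6,6-trimethylcyclohex-1-en-1-yl]-3-methylpent-2-en-4-yn-1-yl}triphenylphosphonium bromide, via allylic bromide 26 (not isolated)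
Conditions: NBS, Me2S, CH2Cl2, −20 → 0 °C; then PPh3, EtOAc, rt
Reagents that add atoms: N-bromosuccinimide, O=C1CCC(=O)N1Br; triphenylphosphine, c1ccc(cc1)P(c1ccccc1)c1ccccc1
Why: Corey–Kim bromination under neutral conditions followed by SN2 quaternisation should keep the 9E geometry that an acid-mediated salt formation would put at risk.

Step 13
Reactants: 27 acetylenic C15 phosphonium bromide; 28 (2E,4E,6E)-2,7-dimethylocta-2,4,6-trienedial (3 equiv)
Product: 31 (3R)-3-(tert-butyldimethylsilyloxy)-7,8-didehydro-12'-apo-β-caroten-12'-al (all-E C25 aldehyde), via ylide 29 (not isolated), via 11Z isomer 30 (not isolated)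
Conditions: NaOMe, MeOH/CH2Cl2, 0 °C → rt; then heptane, reflux, dark, Ar
Reagents that add atoms: none
Why: Wittig reaction of the conjugated ylide with an excess of the dialdehyde should stop at mono-olefination, and the sterically hindered 11Z isomer relaxes thermally to 11E without touching the trisubstituted 9E bond.

Step 14
Reactants: 20 dihydro C15 phosphonium bromide; 31 C25 aldehyde
Product: 34 (3R,3'R)-3-(tert-butyldimethylsilyloxy)-7,8-didehydro-7',8'-dihydro-β,β-caroten-3'-ol, via ylide 32 (not isolated), via 11'Z isomer 33 (not isolated)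
Conditions: NaHMDS (1.05 equiv), THF, −78 → 0 °C; 31, −78 °C → rt; then heptane, reflux, dark, Ar
Reagents that add atoms: none
Why: Wittig reaction forms C11'=C12'; the ylide is much less basic than an alkoxide, so the free 3'-OH should be tolerated, and the hindered 11'Z isomer is relaxed thermally (no iodine, which would scramble 9E and 9'E).

Step 15
Reactants: 34 C40 silyl ether
Product: 35 (3R,3'R)-7,8-didehydro-7',8'-dihydro-β,β-carotene-3,3'-diol (all-E)
Conditions: TBAF, THF, rt, dark; crystallisation
Reagents that add atoms: none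
Why: Fluoride desilylation of the secondary silyl ether is neutral toward the polyene, the alkyne and both carbinol centres.

**Compound list**

1 | N-methoxy-N-methylisobutyramide | CC(C)C(=O)N(C)OC | starting material
2 | isopropenylmagnesium bromide | CC(=C)[Mg]Br | starting material
3 | bromomagnesium hemiaminal (tetrahedral adduct of 1 and 2) | CC(C)C(O[Mg]Br)(N(C)OC)C(C)=C | intermediate (not isolated)
4 | 2,4-dimethylpent-1-en-3-one | CC(C)C(=O)C(C)=C | intermediate
5 | potassium 2,4-dimethylpenta-1,3-dien-3-olate | [K+].[O-]C(=C(C)C)C(C)=C | intermediate (not isolated)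
6 | 2,4-dimethylpenta-1,3-dien-3-yl trifluoromethanesulfonate | CC(C)=C(OS(=O)(=O)C(F)(F)F)C(C)=C | intermediate
7 | (E)-3-methylpent-2-en-4-yn-1-ol | OC/C=C(\C)C#C | starting material
8 | tert-butyldimethyl{[(2E)-3-methylpent-2-en-4-yn-1-yl]oxy}silane | CC(C)(C)[Si](C)(C)OC/C=C(\C)C#C | intermediate
9 | tert-butyldimethyl{[(2E)-3-methylpenta-2,4-dien-1-yl]oxy}silane | CC(C)(C)[Si](C)(C)OC/C=C(\C)C=C | intermediate
10 | 9-borabicyclo[3.3.1]nonane (9-BBN) | B1C2CCCC1CCC2 | starting material
11 | 9-[(3E)-5-(tert-butyldimethylsilyloxy)-3-methylpent-3-en-1-yl]-9-borabicyclo[3.3.1]nonane | CC(C)(C)[Si](C)(C)OC/C=C(\C)CCB1C2CCCC1CCC2 | intermediate (not isolated)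
12 | tert-butyl{[(2E)-3,7-dimethyl-6-(propan-2-ylidene)octa-2,7-dien-1-yl]oxy}dimethylsilane | CC(C)(C)[Si](C)(C)OC/C=C(\C)CCC(=C(C)C)C(C)=C | intermediate
13 | vinylmagnesium bromide | C=C[Mg]Br | starting material
14 | B-chlorodiisopinocampheylborane (DIP-Cl, one enantiomer, from α-pinene; the Ipc groups of 14–16 are written without stereodescriptors) | ClB(C1CC2CC(C1C)C2(C)C)C1CC2CC(C1C)C2(C)C | starting material
15 | B-vinyldiisopinocampheylborane | C=CB(C1CC2CC(C1C)C2(C)C)C1CC2CC(C1C)C2(C)C | intermediate (not isolated)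
16 | cycloadduct borane (Ipc2B on ring C3', on the face that becomes the (R)-carbinol) | CC(C)(C)[Si](C)(C)OC/C=C(\C)CCC1=C(C)C[C@@H](B(C2CC3CC(C2C)C3(C)C)C2CC3CC(C2C)C3(C)C)CC1(C)C | intermediate (not isolated)
17 | (1R)-4-[(3E)-5-(tert-butyldimethylsilyloxy)-3-methylpent-3-en-1-yl]-3,5,5-trimethylcyclohex-3-en-1-ol | CC(C)(C)[Si](C)(C)OC/C=C(\C)CCC1=C(C)C[C@@H](O)CC1(C)C | intermediate
18 | (1R)-4-[(3E)-5-hydroxy-3-methylpent-3-en-1-yl]-3,5,5-trimethylcyclohex-3-en-1-ol | OC/C=C(\C)CCC1=C(C)C[C@@H](O)CC1(C)C | intermediate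
19 | (1R)-4-[(3E)-5-bromo-3-methylpent-3-en-1-yl]-3,5,5-trimethylcyclohex-3-en-1-ol | BrC/C=C(\C)CCC1=C(C)C[C@@H](O)CC1(C)C | intermediate (not isolated)
20 | {(2E)-5-[(4R)-4-hydroxy-2,6,6-trimethylcyclohex-1-en-1-yl]-3-methylpent-2-en-1-yl}triphenylphosphonium bromide | C(/C=C(\C)CCC1=C(C)C[C@@H](O)CC1(C)C)[P+](c1ccccc1)(c1ccccc1)c1ccccc1.[Br-] | intermediate
21 | (4R,6R)-4-hydroxy-2,2,6-trimethylcyclohexanone (actinol) | O=C1[C@H](C)C[C@@H](O)CC1(C)C | starting material
22 | (4R,6R)-4-(tert-butyldimethylsilyloxy)-2,2,6-trimethylcyclohexanone | O=C1[C@H](C)C[C@@H](O[Si](C)(C)C(C)(C)C)CC1(C)C | intermediate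
23 | lithium (4R)-4-(tert-butyldimethylsilyloxy)-2,6,6-trimethylcyclohex-1-en-1-olate | [Li+].[O-]C1=C(C)C[C@@H](O[Si](C)(C)C(C)(C)C)CC1(C)C | intermediate (not isolated)
24 | (4R)-4-(tert-butyldimethylsilyloxy)-2,6,6-trimethylcyclohex-1-en-1-yl trifluoromethanesulfonate | CC1=C(OS(=O)(=O)C(F)(F)F)C(C)(C)C[C@H](O[Si](C)(C)C(C)(C)C)C1 | intermediate
25 | (2E)-5-[(4R)-4-(tert-butyldimethylsilyloxy)-2,6,6-trimethylcyclohex-1-en-1-yl]-3-methylpent-2-en-4-yn-1-ol | CC1=C(C#C/C(C)=C/CO)C(C)(C)C[C@H](O[Si](C)(C)C(C)(C)C)C1 | intermediate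
26 | (2E)-1-bromo-5-[(4R)-4-(tert-butyldimethylsilyloxy)-2,6,6-trimethylcyclohex-1-en-1-yl]-3-methylpent-2-en-4-yne | CC1=C(C#C/C(C)=C/CBr)C(C)(C)C[C@H](O[Si](C)(C)C(C)(C)C)C1 | intermediate (not isolated)
27 | {(2E)-5-[(4R)-4-(tert-butyldimethylsilyloxy)-2,6,6-trimethylcyclohex-1-en-1-yl]-3-methylpent-2-en-4-yn-1-yl}triphenylphosphonium bromide | CC1=C(C#C/C(C)=C/C[P+](c2ccccc2)(c2ccccc2)c2ccccc2)C(C)(C)C[C@H](O[Si](C)(C)C(C)(C)C)C1.[Br-] | intermediate
28 | (2E,4E,6E)-2,7-dimethylocta-2,4,6-trienedial (C10 dialdehyde) | O=C/C(C)=C/C=C/C=C(C)/C=O | starting material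
29 | triphenylphosphonium ylide of 27 | CC1=C(C#C/C(C)=C/C=P(c2ccccc2)(c2ccccc2)c2ccccc2)C(C)(C)C[C@H](O[Si](C)(C)C(C)(C)C)C1 | intermediate (not isolated)
30 | (11Z) isomer of 31 | CC1=C(C#C/C(C)=C/C=C\C(C)=C\C=C\C=C(C)\C=O)C(C)(C)C[C@H](O[Si](C)(C)C(C)(C)C)C1 | intermediate (not isolated)
31 | (3R)-3-(tert-butyldimethylsilyloxy)-7,8-didehydro-12'-apo-β-caroten-12'-al (all-E) | CC1=C(C#C/C(C)=C/C=C/C(C)=C/C=C/C=C(C)/C=O)C(C)(C)C[C@H](O[Si](C)(C)C(C)(C)C)C1 | intermediate
32 | triphenylphosphonium ylide of 20 | C(/C=C(\C)CCC1=C(C)C[C@@H](O)CC1(C)C)=P(c1ccccc1)(c1ccccc1)c1ccccc1 | intermediate (not isolated)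
33 | (11'Z) isomer of 34 | CC1=C(C#C/C(C)=C/C=C/C(C)=C/C=C/C=C(C)/C=C\C=C(/C)CCC2=C(C)C[C@@H](O)CC2(C)C)C(C)(C)C[C@H](O[Si](C)(C)C(C)(C)C)C1 | intermediate (not isolated)
34 | (3R,3'R)-3-(tert-butyldimethylsilyloxy)-7,8-didehydro-7',8'-dihydro-β,β-caroten-3'-ol (all-E) | CC1=C(C#C/C(C)=C/C=C/C(C)=C/C=C/C=C(C)/C=C/C=C(\C)CCC2=C(C)C[C@@H](O)CC2(C)C)C(C)(C)C[C@H](O[Si](C)(C)C(C)(C)C)C1 | intermediate
35 | (3R,3'R)-7,8-didehydro-7',8'-dihydro-β,β-carotene-3,3'-diol (all-E) | CC1=C(C#C/C(C)=C/C=C/C(C)=C/C=C/C=C(C)/C=C/C=C(\C)CCC2=C(C)C[C@@H](O)CC2(C)C)C(C)(C)C[C@H](O)C1 | target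

**Step count and risks**

Total step count: 15. Longest linear sequence: 8 steps (3, 4, 5, 6, 7, 8, 14, 15).

Steps most likely to fail:

Step 6 (labelled). The bulky vinylborane may add too slowly to the congested diene, so that loss of α-pinene by retro-hydroboration takes over, or it may add with poor facial selectivity. The fallback uses known chemistry only and takes C3' from actinol. It sets out from alkylborane 11 (made from 9 and 10 as in step 5) and enol triflate 24: B-alkyl Suzuki–Miyaura coupling (PdCl2(dppf), aq. K3PO4, DMF) should give the bis-silyl ether tert-butyl({(2E)-5-[(4R)-4-(tert-butyldimethylsilyloxy)-2,6,6-trimethylcyclohex-1-en-1-yl]-3-methylpent-2-en-1-yl}oxy)dimethylsilane F1, and TBAF in THF removes both silyl groups, so that the route is rejoined at diol 18.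

Step 5. Transmetalation of the sp3 borane to the congested dienyl-palladium centre may be slow, so that protodeboronation or β-hydride elimination consumes the borane. The fallback moves the coupling into an iron/Grignard manifold and sets out from 11 and 6: iodinolysis of 11 (I2, NaOMe, MeOH) should give tert-butyl{[(2E)-5-iodo-3-methylpent-2-en-1-yl]oxy}dimethylsilane F2; magnesium in THF converts it into the Grignard reagent [(3E)-5-(tert-butyldimethylsilyloxy)-3-methylpent-3-en-1-yl]magnesium iodide F3; iron-catalysed Kumada-type coupling of F3 with triflate 6 (Fe(acac)3, THF/NMP, −30 °C) comes back to the route at triene 12.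

Step 14. The non-stabilised allylic ylide may give a Z-rich C11'=C12' bond that does not relax fully on heating, and the 9'E geometry may erode in the ylide. The fallback replaces the ylide by a phosphonate carbanion and sets out from diol 18: Corey–Kim bromination to 19 as in step 8, then Arbuzov reaction with triethyl phosphite (90 °C), should give diethyl {(2E)-5-[(4R)-4-hydroxy-2,6,6-trimethylcyclohex-1-en-1-yl]-3-methylpent-2-en-1-yl}phosphonate F4; Horner–Wadsworth–Emmons olefination of aldehyde 31 with F4 (KOtBu, 2.2 equiv, THF, −30 °C → rt) is expected to be E-selective and returns to the route at 34.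

**Further compounds**

F1 | step 6 | tert-butyl({(2E)-5-[(4R)-4-(tert-butyldimethylsilyloxy)-2,6,6-trimethylcyclohex-1-en-1-yl]-3-methylpent-2-en-1-yl}oxy)dimethylsilane | CC(C)(C)[Si](C)(C)OC/C=C(\C)CCC1=C(C)C[C@@H](O[Si](C)(C)C(C)(C)C)CC1(C)C
F2 | step 5 | tert-butyl{[(2E)-5-iodo-3-methylpent-2-en-1-yl]oxy}dimethylsilane | CC(C)(C)[Si](C)(C)OC/C=C(\C)CCI
F3 | step 5 | [(3E)-5-(tert-butyldimethylsilyloxy)-3-methylpent-3-en-1-yl]magnesium iodide | CC(C)(C)[Si](C)(C)OC/C=C(\C)CC[Mg]I
F4 | step 14 | diethyl {(2E)-5-[(4R)-4-hydroxy-2,6,6-trimethylcyclohex-1-en-1-yl]-3-methylpent-2-en-1-yl}phosphonate | CCOP(=O)(OCC)C/C=C(\C)CCC1=C(C)C[C@@H](O)CC1(C)C
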